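## Structural features

Botryotin E (18) is a C20 diterpenoid monoacetate in which a trans-decalin (ring A: C1–C5, C10; ring B: C5–C10) is fused through the C8–C9 bond to a bicyclo[3.2.1]oct-6-ene. The atom labels used for every compound below are: C9=C11 (two-carbon bridge), C12 (bridgehead CH), C15 (one-carbon bridge, CHOH), C14–C13–C16 (three-carbon bridge), C17 (CH2OAc on C16), C18 (CH2OH on C4), C19 and C20 (methyls on C4 and C10). Ring C is the cyclopentene C8–C9=C11–C12–C15 and ring D the cyclohexane C8–C14–C13–C16–C12–C15; C8 is a quaternary carbon common to rings B, C and D, and C9 is fully substituted as well. The decalin carries C4 (β-CH3, α-CH2OH), C5 (α-H) and C10 (β-CH3), which is the pattern and absolute configuration of the abietane resin acids. In the bicycle, C15 lies on the β face (the side of the C10 methyl) with its hydroxyl turned toward the C9=C11 bridge, the three-carbon bridge lies on the α face, and C16 carries an equatorial tertiary hydroxyl and an axial CH2OAc; the two groups of adjacent stereocentres, C4/C5/C10 and C8/C15/C12/C16, communicate only through the sp2 carbon C9. Fragile elements are the primary acetate beside a free tertiary alcohol (acyl shift, hydrolysis), the 1,3-dioxygen pattern C15–C12–C16 (retro-aldol whenever one of the two carbons is a carbonyl), the strained trisubstituted alkene, and two neopentyl primary oxygens (C17, C18) that must be told apart. The real difficulty is C8, a quaternary stereocentre at the junction of three rings, next to fully substituted C9 and one atom from quaternary C10; its configuration decides on which face the one-carbon and the three-carbon bridge lie. The key step exploits that C8 carries both the oxygenated bridge carbon C15 and the methylene C14, and that C8, C9, C11, C12 and C15 form a five-membered ring. A 2-acyl-2-(one-carbon)cyclopentane is the product pattern of a 1,2-acyl shift in a six-membered α,β-epoxy ketone, so putting C14 back between C8 and C15 turns ring C into ring C of a 13-oxopodocarp-8(14)-ene, an abietane skeleton that already owns rings A and B of the target.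

## Logic of the disconnections

18 ⇒ 17. The C17–O bond of the acetate is cut, so that C16–O–C17 becomes an oxirane. This makes the primary acetate and the tertiary alcohol in one operation and avoids ever having to differentiate the two neopentyl primary hydroxyls. The acetate then never has to survive another step. The forward step must be an SN2 opening at C17 under buffered conditions so that the acyl group stays on the primary oxygen.

17 ⇒ 16 ⇒ 15. The O–Si bond at C18 and then the C16–C17 bond are cut (methylene transfer to a C16 ketone). C17 is the only carbon of ring D that is not part of the bicycle, and adding it last lets the ring geometry set C16. The forward step must deliver CH2 axially, from the side of the one-carbon bridge, to the C16 ketone.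

15 ⇒ 14 ⇒ 13. The oxidation level at C16 is adjusted and the C15–H bond is cut. C15 becomes a ketone, and the C16 hydroxyl of 13 serves as the internal hydride carrier. This reduces C15 and C16 to one β-hydroxy ketone. The demands are an axial C16 hydroxyl in 13, hydride delivery from the ring D side, and then an oxidation that distinguishes the two secondary carbinols of 14.

13 ⇒ 12. The C12–C16 bond is cut (retro-aldol). This opens ring D and the whole bridged system to a 6-6-5 tricycle with a three-carbon aldehyde chain on C8. The forward aldol must go through the α-carbon C12 of an ambident dienolate and through a chelated transition state.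

12 ⇒ 11 ⇒ 9 ⇒ 8 ⇒ 7. In turn: the C13–C16 bond is cut (C16 is carbon monoxide); the C9=C11 bond is moved back to C11=C12 and then saturated; the C13=C14 bond is cut (C13 is a Wittig methylene). What remains is a cyclopentanone whose quaternary C8 carries only a formyl group. The demands are a chemoselective hydroformylation of the vinyl group, a kinetic α-protonation of the dienolate, and a dehydrogenation that can only go one way because C8 is quaternary.

7 ⇒ 6 (key disconnection). The C8–C15 bond is cut and the C14–C15 bond restored, the reverse of a 1,2-acyl shift. The five-membered ring C and the quaternary stereocentre C8 disappear; what is left is a trisubstituted α,β-epoxy ketone in a six-membered ring, and the skeleton becomes that of a podocarpane. The forward step needs the epoxide on the α face, and acyl rather than hydride migration.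

6 ⇒ 5 ⇒ 3 ⇒ 2 ⇒ 1. The epoxide oxygen is removed, the C15 carbonyl is traced back to an isopropylidene group (lost as acetone), and C18 is returned to the carboxylic acid level. This reaches 1, which supplies 17 of the 20 skeletal carbons and the stereocentres C4, C5 and C10. The demands are an ozonolysis that takes only the tetrasubstituted double bond of the diene and an α-face nucleophilic epoxidation.

## Other disconnections considered

Alternative 1: (the first that comes to mind, a biomimetic bicyclo[2.2.2] to bicyclo[3.2.1] shift.) Cut: the C11–C12 bond is exchanged for a C11–C16 bond, which leads to the bicyclo[2.2.2]octene A2; A2 is cut at C8–C15 and C12–C16 into the ring C diene A1 and vinylene carbonate. Forward key step: Diels–Alder addition, then ionisation at C12 and shift of the alkenyl carbon C11 from C16 to C12 with capture of the C16 cation by water. Ground for preferring the chosen plan: A2 requires the dienophile to add to the β face of A1, syn to the C10 methyl that is 1,3 to C8, whereas addition to the open α face would lead to the C8 epimer. In addition, the alkenyl shift needs the C12 leaving group anti to the C9=C11 bridge while the C15 oxygen must be syn to it, a trans arrangement that a cis dienophile cannot supply. C15 and C16 would therefore need extra corrective steps.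

Alternative 2: Cut: C8–C14 and C12–C16, a (4+3) disconnection of the three-carbon bridge. Forward key step: cyclopropanation of the C11=C12 bond of the ring-B-fused cyclopentadienone ketal A3 by the rhodium vinylcarbenoid from methyl 2-diazobut-3-enoate (a dirhodium tetracarboxylate such as Rh2(OAc)4), followed by divinylcyclopropane Cope rearrangement to A4. Ground: the step is matched, since the large bridge enters anti to the C10 methyl, and it brings C17 with it. But A3 has to be built by cyclopentannulation onto a decalone whose carbonyl carbon C9 sits between two quaternary carbons. A3 is also a 5,5-dialkoxycyclopentadiene prone to dimerisation and to oxonium ylide formation with the carbenoid. After the key step, C16 still needs hydration and C15 a face-selective reduction. The estimate is well over twenty steps against fifteen.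

Alternative 3: Cut: C8–C9 and C11–C12, a (5+2) disconnection that makes ring D from an arene. Forward key step: oxidative dearomatisation of phenol A5 with PhI(OAc)2 and intramolecular cycloaddition of the phenoxonium ion with the tethered silyl enol ether to give the bicyclo[3.2.1]octenedione A6, which closes ring B at the same time. Ground: the arene delivers both oxygens of ring D cheaply. But A5 needs a seco-ring-B cyclohexane with three contiguous stereocentres (C4, C5, C10) that is harder to make than the decalin itself. The C9=C11 bond must be made afterwards by eliminating the C9 silyloxy group. The face of the arene that is attacked is controlled only through the forming ring B, and the first bond (C11–C12) has no ring-size advantage.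

Key step: step 5

Assumption: (+)-neoabietic acid of the natural abietane series (4α-CO2H, 4β-CH3, 5α-H, 9α-H, 10β-CH3) is taken as a purchasable resin acid; the α face is the face opposite the C10 methyl throughout.

## Route

Step 1
Reactants: 1 (+)-neoabietic acid (abieta-8(14),13(15)-dien-18-oic acid; the isopropylidene group sits on the ring carbon that becomes C15)
Product: 2 abieta-8(14),13(15)-dien-18-ol
Conditions: LiAlH4, THF, 0 °C to reflux; aqueous work-up
Reagents that add atoms: none
Why: LiAlH4 reduction of the carboxylic acid to the primary alcohol C18; the diene and the stereocentres C4, C5, C9 and C10 are untouched, and doing this first avoids any later hydride step in the presence of ketones, the oxirane or the acetate.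

Step 2
Reactants: 2 abieta-8(14),13(15)-dien-18-ol
Product: 3 18-(tert-butyldiphenylsilyloxy)abieta-8(14),13(15)-diene
Conditions: tBuPh2SiCl, imidazole, DMAP (cat.), DMF, 40 °C
Reagents that add atoms: tert-butyl(chloro)diphenylsilane, CC(C)(C)[Si](Cl)(c1ccccc1)c1ccccc1
Why: Silylation of the neopentyl primary alcohol; the silyl ether should survive ozone, alkaline peroxide, BF3, ylides, IBX and alkoxide or amide bases, and is removed by fluoride in step 14 before the acetate is introduced.

Step 3
Reactants: 3 18-(tert-butyldiphenylsilyloxy)abieta-8(14),13(15)-diene
Product: 5 silyl-protected 13-oxopodocarp-8(14)-ene (six-membered enone C15(=O)–C14H=C8 and 9α-H), via methoxy hydroperoxide 4 (not isolated)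
Conditions: O3 (1 equiv, Sudan Red 7B indicator), CH2Cl2–MeOH, NaHCO3, −78 °C; then Me2S, −78 °C to 20 °C
Reagents that add atoms: ozone, [O-][O+]=O (methanol, CO, is held only in intermediate 4)
Why: Ozonolysis (Criegee mechanism): electrophilic ozone should take the tetrasubstituted isopropylidene double bond of the diene first, and the enone that results is deactivated toward a second addition; methanol traps the carbonyl oxide as 4, which Me2S reduces to the ketone. No stereocentre is formed.

Step 4
Reactants: 5 silyl-protected 13-oxopodocarp-8(14)-ene
Product: 6 8α,14α-epoxy ketone (oxirane across C8–C14 on the α face, C15 ketone, 9α-H)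
Conditions: 30% H2O2, NaOH (aq, cat.), MeOH–THF, 0 °C to 20 °C
Reagents that add atoms: hydrogen peroxide, OO
Why: Weitz–Scheffer nucleophilic epoxidation of the β,β-disubstituted enone; hydroperoxide should add to C8 axially on the α face, cis to H9 and away from the C10 methyl that is 1,3-diaxial to the β face of C8, and ring closure on the same face fixes C8 and C14.

Step 5
Reactants: 6 8α,14α-epoxy ketone
Product: 7 ring-contracted keto aldehyde (cis-fused 6-6-5 tricycle; cyclopentanone C8–C9–C11–C12–C15(=O); quaternary C8 with C15 on the β face and the formyl group C14 on the α face; 9α-H)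
Conditions: BF3·OEt2 (1.1 equiv), CH2Cl2, −20 °C to 0 °C, 15 min; NaHCO3 quench
Reagents that add atoms: none
Why: BF3 coordinates the oxirane oxygen and the C8–O bond, the one to the fully substituted carbon, lengthens; as positive charge develops at C8 the acyl carbon C15 moves from C14 to C8 through a three-centre transition state while C14 keeps the oxygen as the formyl group, which is the Lewis-acid rearrangement of α,β-epoxy ketones to β-dicarbonyl compounds by 1,2-acyl shift (a semipinacol-type process; the closest case is the contraction of 3,5,5-trimethylcyclohex-2-enone oxide to a 2-formylcyclopentanone). The shift contracts the six-membered ring (C8, C9, C11, C12, C15, C14) to ring C of the target (C8, C9, C11, C12, C15); the ring is closed by migration, not by cyclisation, and C14 is expelled as the one-carbon handle for the three-carbon bridge. The only new stereocentre is the quaternary C8: C15 arrives on the face opposite to the departing oxygen, so the α-epoxide should give C15 on the β face and the formyl group on the α face, the arrangement of the target, and the cis ring fusion that this creates (H9 and C14 both α) is also the less strained one. C9 keeps its α hydrogen because it never becomes planar. The selectivity needed is acyl shift over hydride shift from C14 (which would give the C14/C15 diketone) and over shifts of ring B bonds; it rests on the high migratory aptitude of an acyl group toward a tertiary cationic centre, and short contact at low temperature keeps the non-enolisable β-keto aldehyde from losing its formyl group.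

Step 6
Reactants: 7 ring-contracted keto aldehyde
Product: 8 vinyl ketone (C8 carries the α vinyl group C14=C13)
Conditions: Ph3PCH3Br, KN(SiMe3)2, THF, 0 °C; then 7, −78 °C to 0 °C
Reagents that add atoms: methyltriphenylphosphonium bromide, C[P+](c1ccccc1)(c1ccccc1)c1ccccc1.[Br-]
Why: Wittig methylenation; the aldehyde reacts far faster than the ketone flanked by the quaternary C8, and C8 cannot epimerise. The new carbon is C13.

Step 7
Reactants: 8 vinyl ketone
Product: 9 conjugated cyclopentenone (C15=O, C11=C12, 9α-H, α-vinyl on C8)
Conditions: IBX (2 equiv), DMSO–toluene, 70 °C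
Reagents that add atoms: none
Why: IBX dehydrogenation of a ketone to its enone; C8 is quaternary, so enolisation and loss of hydrogen can only occur on the C12–C11 side, and there is no δ-hydrogen for over-oxidation.

Step 8
Reactants: 9 conjugated cyclopentenone
Product: 11 β,γ-unsaturated ketone (C9=C11, C12H2, C15=O), via potassium dienolate 10 (not isolated)
Conditions: KOtBu (1.5 equiv), tBuOH–THF, 0 °C; then inverse quench into AcOH–THF, −78 °C
Reagents that add atoms: none
Why: Base-mediated deconjugation: the only acidic hydrogen of 9 is the γ-hydrogen H9 on the convex face of the cis-fused bicycle, so KOtBu gives the through-conjugated dienolate 10, and kinetic protonation of such dienolates occurs at the α-carbon C12, which leaves the double bond at C9=C11. The stereocentre C9 is deleted and C8 is unaffected.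

Step 9
Reactants: 11 β,γ-unsaturated ketone
Product: 12 keto aldehyde (C8 carries the α chain C14H2–C13H2–C16HO)
Conditions: Rh(acac)(CO)2 (2 mol %), Xantphos (4 mol %), CO/H2 (1:1, 20 bar), toluene, 70 °C
Reagents that add atoms: carbon monoxide, [C-]#[O+]
Why: Rhodium-catalysed hydroformylation; a vinyl group on a quaternary carbon can only give the linear aldehyde, and the hindered trisubstituted C9=C11 bond and the ketone are left alone under these neutral conditions. The carbonyl carbon introduced is C16.

Step 10
Reactants: 12 keto aldehyde
Product: 13 bridged ene-ketol (bicyclo[3.2.1]oct-6-en-8-one: C15=O, C9=C11, C12–C16 bond, axial hydroxyl on C16)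
Conditions: LiN(SiMe3)2 (1.05 equiv), THF (0.01 M), −78 °C; AcOH quench at −78 °C
Reagents that add atoms: none
Why: Intramolecular aldol addition: the doubly activated C12 methylene (α to the ketone and allylic) gives the lithium dienolate, whose α-carbon C12 is the only nucleophilic site that can reach the aldehyde without forming a bond to C9 between two quaternary carbons; the 6-exo-trig closure C12–C16 makes ring D and the bicyclo[3.2.1]octene. The tether on the α face of C8 fixes C12, and the lithium-bridged closed transition state (Zimmerman–Traxler type) should place the C16 oxygen axial, cis to the C15 carbonyl.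

Step 11
Reactants: 13 bridged ene-ketol
Product: 14 diol (C15 hydroxyl turned toward the C9=C11 bridge, C16 axial hydroxyl)
Conditions: Me4NBH(OAc)3, MeCN–AcOH (1:1), −30 °C to 0 °C
Reagents that add atoms: none
Why: Evans–Saksena reduction: the axial C16 hydroxyl exchanges onto boron and hydride is delivered intramolecularly through a six-membered transition state to the face of the C15 carbonyl that looks at ring D, so the new hydroxyl points toward the C9=C11 bridge (anti-1,3-diol), as in the target. Without internal delivery neither face is clearly preferred (C10 methyl on one side, axial hydrogens of ring D on the other).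

Step 12
Reactants: 14 diol
Product: 15 hydroxy ketone (C16=O, C15 hydroxyl retained)
Conditions: Dess–Martin periodinane (1.05 equiv), NaHCO3, CH2Cl2, 0 °C
Reagents that add atoms: none
Why: Dess–Martin oxidation; the axial C16 carbinol is an ordinary cyclohexanol that gains strain relief on oxidation, whereas the C15 carbinol is flanked by the quaternary C8 and would become a strained bicyclo[3.2.1]octan-8-one with a compressed C–CO–C angle, so one equivalent of oxidant at 0 °C should take C16 selectively.

Step 13
Reactants: 15 hydroxy ketone
Product: 16 spiro-epoxide (oxirane C16–O–C17 with axial CH2 and equatorial oxygen)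
Conditions: Me3SI, KN(SiMe3)2, THF, −10 °C; then 15, −10 °C to 20 °C
Reagents that add atoms: trimethylsulfonium iodide, C[S+](C)C.[I-]
Why: Corey–Chaykovsky epoxidation: dimethylsulfonium methylide adds irreversibly and, as with cyclohexanones, axially, here from the side of the one-carbon bridge past the axial hydrogens on C14 and C15 and away from the C11 bridge that shields the equatorial side; ring closure gives axial CH2 (C17) and equatorial oxygen, the C16 configuration of the target. The preformed ylide is too weak a base to deprotonate the C15 hydroxyl to a useful extent.

Step 14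
Reactants: 16 spiro-epoxide
Product: 17 epoxy diol (free hydroxyls at C15 and C18)
Conditions: Bu4NF, THF, 20–40 °C
Reagents that add atoms: none
Why: Fluoride-mediated cleavage of the silyl ether; the oxirane and the hindered alcohols are stable to Bu4NF at this temperature, and removing the silyl group now means that no deprotection is needed in the presence of the acetate.

Step 15
Reactants: 17 epoxy diol
Product: 18 botryotin E
Conditions: CsOAc (5 equiv), AcOH (3 equiv), DMF, 80 °C
Reagents that add atoms: caesium acetate, CC(=O)[O-].[Cs+] (the proton comes from acetic acid)
Why: SN2 opening of the 2,2-disubstituted oxirane by acetate at the primary carbon C17, with the C16–O bond and hence the C16 configuration retained; acetic acid protonates the tertiary alkoxide so that the acetyl group stays on the primary oxygen, and the free hydroxyls at C15 and C18 need no protection.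

## Compound list

1 | (+)-neoabietic acid, abieta-8(14),13(15)-dien-18-oic acid | CC(C)=C1CC[C@H]2C(=C1)CC[C@H]3[C@](C)(C(=O)O)CCC[C@]23C | starting material
2 | abieta-8(14),13(15)-dien-18-ol | CC(C)=C1CC[C@H]2C(=C1)CC[C@H]3[C@](C)(CO)CCC[C@]23C | intermediate
3 | 18-(tert-butyldiphenylsilyloxy)abieta-8(14),13(15)-diene | CC(C)=C1CC[C@H]2C(=C1)CC[C@H]3[C@](C)(CO[Si](c4ccccc4)(c4ccccc4)C(C)(C)C)CCC[C@]23C | intermediate
4 | methoxy hydroperoxide (hydroperoxy and methoxy on the future C15, both epimers, C8=C14 retained) | COC1(OO)CC[C@H]2C(=C1)CC[C@H]3[C@](C)(CO[Si](c4ccccc4)(c4ccccc4)C(C)(C)C)CCC[C@]23C | intermediate (not isolated)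
5 | silyl-protected 13-oxopodocarp-8(14)-ene (enone C15(=O)–C14H=C8, 9α-H) | O=C1CC[C@H]2C(=C1)CC[C@H]3[C@](C)(CO[Si](c4ccccc4)(c4ccccc4)C(C)(C)C)CCC[C@]23C | intermediate
6 | 8α,14α-epoxy ketone | O=C1CC[C@H]2[C@]3(O[C@H]31)CC[C@H]4[C@](C)(CO[Si](c5ccccc5)(c5ccccc5)C(C)(C)C)CCC[C@]24C | intermediate
7 | ring-contracted keto aldehyde (C8: C15 β, formyl C14 α; 9α-H) | O=C[C@]12CC[C@H]3[C@](C)(CO[Si](c4ccccc4)(c4ccccc4)C(C)(C)C)CCC[C@]3(C)[C@H]1CCC2=O | intermediate
8 | vinyl ketone (α-vinyl on C8) | C=C[C@]12CC[C@H]3[C@](C)(CO[Si](c4ccccc4)(c4ccccc4)C(C)(C)C)CCC[C@]3(C)[C@H]1CCC2=O | intermediate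
9 | conjugated cyclopentenone (C11=C12) | C=C[C@]12CC[C@H]3[C@](C)(CO[Si](c4ccccc4)(c4ccccc4)C(C)(C)C)CCC[C@]3(C)[C@H]1C=CC2=O | intermediate
10 | potassium dienolate (C15(OK)=C12–C11=C9) | [K+].C=C[C@]12CC[C@H]3[C@](C)(CO[Si](c4ccccc4)(c4ccccc4)C(C)(C)C)CCC[C@]3(C)C1=CC=C2[O-] | intermediate (not isolated)
11 | β,γ-unsaturated ketone (C9=C11) | C=C[C@]12CC[C@H]3[C@](C)(CO[Si](c4ccccc4)(c4ccccc4)C(C)(C)C)CCC[C@]3(C)C1=CCC2=O | intermediate
12 | keto aldehyde (α-CH2CH2CHO on C8) | O=CCC[C@]12CC[C@H]3[C@](C)(CO[Si](c4ccccc4)(c4ccccc4)C(C)(C)C)CCC[C@]3(C)C1=CCC2=O | intermediate
13 | bridged ene-ketol (C15=O, axial C16 OH) | O[C@H]1CC[C@]23CC[C@H]4[C@](C)(CO[Si](c5ccccc5)(c5ccccc5)C(C)(C)C)CCC[C@]4(C)C2=C[C@H]1C3=O | intermediate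
14 | diol (C15 OH syn to C9=C11, axial C16 OH) | O[C@H]1CC[C@]23CC[C@H]4[C@](C)(CO[Si](c5ccccc5)(c5ccccc5)C(C)(C)C)CCC[C@]4(C)C2=C[C@H]1[C@H]3O | intermediate
15 | hydroxy ketone (C16=O) | O=C1CC[C@]23CC[C@H]4[C@](C)(CO[Si](c5ccccc5)(c5ccccc5)C(C)(C)C)CCC[C@]4(C)C2=C[C@H]1[C@H]3O | intermediate
16 | spiro-epoxide (axial C17, equatorial O) | C1O[C@@]12CC[C@]34CC[C@H]5[C@](C)(CO[Si](c6ccccc6)(c6ccccc6)C(C)(C)C)CCC[C@]5(C)C3=C[C@H]2[C@H]4O | intermediate
17 | epoxy diol | C1O[C@@]12CC[C@]34CC[C@H]5[C@](C)(CO)CCC[C@]5(C)C3=C[C@H]2[C@H]4O | intermediate
18 | botryotin E | CC(=O)OC[C@@]1(O)CC[C@]23CC[C@H]4[C@](C)(CO)CCC[C@]4(C)C2=C[C@H]1[C@H]3O | target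

## Step count and least certain steps

Total step count: 15. Longest linear sequence: 15 steps (the route is linear from 1).

Step 5 (key step). Most likely to go wrong: a competing 1,2-hydride shift from C14, because in the rigid oxirane the C14–H bond is at least as well aligned with the developing vacancy at C8 as the ring bond C14–C15, and retro-Claisen loss of the formyl group during work-up; both processes lose the quaternary centre.

Step 10. Most likely to go wrong: loss of site control in the ambident dienolate (bond formation through C9, or proton return to C9 that reconjugates the enone and opens a Michael pathway for the aldehyde enolate), addition of the amide base to the aldehyde, and incomplete control at C16; the substrate also depends on the kinetic protonation of step 8 having left no conjugated enone.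

Step 13. Most likely to go wrong: poor facial selectivity of the methylene transfer (approach from the equatorial side), or base-induced retro-aldol opening of the C12–C15 bond of the β-hydroxy ketone. Fallback, setting out from 15 and returning at 18: Petasis methylenation (Cp2TiMe2 in excess, toluene, 65 °C), which is not basic, gives the exocyclic alkene F5. Dihydroxylation (OsO4 cat., N-methylmorpholine N-oxide) gives triol F6. Acetylation of the primary hydroxyl (AcCl, 2,4,6-collidine, −78 °C) gives acetate F7, and HF·pyridine removes the silyl group to give 18. Because the ylide delivers carbon and the osmium reagent delivers oxygen to C16, the two sequences use the same facial bias in opposite senses, so whichever face of C16 is the more open, one of them leads to the natural configuration.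

Step 12. Most likely to go wrong: insufficient discrimination between the two secondary carbinols and over-oxidation to the diketone. Fallback, setting out from 14 and returning at 17: both hydroxyls are silylated (Et3SiOTf, 2,6-lutidine) to the bis-silyl ether F1. Methanolysis under mild acid (pyridinium p-toluenesulfonate, MeOH, 0 °C) frees the less hindered C16 hydroxyl and gives alcohol F2; unreacted or over-cleaved material can be recycled. Dess–Martin oxidation gives ketone F3, methylene transfer as in step 13 gives epoxide F4, and Bu4NF removes both silyl groups to give 17. This variant also protects the C15 hydroxyl during the ylide step.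

## Further compounds

F1 | step 12 | bis(triethylsilyl) ether of 14 | CC[Si](CC)(CC)O[C@H]1CC[C@]23CC[C@H]4[C@](C)(CO[Si](c5ccccc5)(c5ccccc5)C(C)(C)C)CCC[C@]4(C)C2=C[C@H]1[C@H]3O[Si](CC)(CC)CC
F2 | step 12 | C15 triethylsilyl ether with free axial C16 hydroxyl | O[C@H]1CC[C@]23CC[C@H]4[C@](C)(CO[Si](c5ccccc5)(c5ccccc5)C(C)(C)C)CCC[C@]4(C)C2=C[C@H]1[C@H]3O[Si](CC)(CC)CC
F3 | step 12 | C16 ketone with C15 triethylsilyl ether | O=C1CC[C@]23CC[C@H]4[C@](C)(CO[Si](c5ccccc5)(c5ccccc5)C(C)(C)C)CCC[C@]4(C)C2=C[C@H]1[C@H]3O[Si](CC)(CC)CC
F4 | step 12 | spiro-epoxide with C15 triethylsilyl ether | C1O[C@@]12CC[C@]34CC[C@H]5[C@](C)(CO[Si](c6ccccc6)(c6ccccc6)C(C)(C)C)CCC[C@]5(C)C3=C[C@H]2[C@H]4O[Si](CC)(CC)CC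
F5 | step 13 | exocyclic alkene (C16=C17H2, C15 hydroxyl free) | C=C1CC[C@]23CC[C@H]4[C@](C)(CO[Si](c5ccccc5)(c5ccccc5)C(C)(C)C)CCC[C@]4(C)C2=C[C@H]1[C@H]3O
F6 | step 13 | triol (equatorial C16 OH, axial CH2OH, C15 OH; C18 silyl ether) | OC[C@@]1(O)CC[C@]23CC[C@H]4[C@](C)(CO[Si](c5ccccc5)(c5ccccc5)C(C)(C)C)CCC[C@]4(C)C2=C[C@H]1[C@H]3O
F7 | step 13 | 18-O-silyl botryotin E | CC(=O)OC[C@@]1(O)CC[C@]23CC[C@H]4[C@](C)(CO[Si](c5ccccc5)(c5ccccc5)C(C)(C)C)CCC[C@]4(C)C2=C[C@H]1[C@H]3O
A1 | alternative 1 | ring C diene (C8=C9–C11=C16, acetoxymethyl on C16) | CC(=O)OCC1=CC2=C(CC1)CC[C@H]3[C@](C)(CO)CCC[C@]23C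
A2 | alternative 1 | bicyclo[2.2.2]octene carbonate (bridgeheads C8 and C16; bridges C9=C11, C13–C14 and C15–C12 with the cis carbonate syn to the alkene; C15 on the β face) | CC(=O)OC[C@]12CC[C@@]3(CC[C@H]4[C@](C)(CO)CCC[C@]4(C)C3=C1)[C@@H]5OC(=O)O[C@H]25
A3 | alternative 2 | ring-B-fused cyclopentadienone dimethyl ketal (C8=C9–C11=C12, C15(OMe)2) | COC1(OC)C=CC2=C1CC[C@H]3[C@](C)(CO[Si](C)(C)C(C)(C)C)CCC[C@]23C
A4 | alternative 2 | bicyclo[3.2.1]octa-2,6-diene ester (C16(CO2Me)=C13, C9=C11, C15 ketal) | COC(=O)C1=CC[C@]23CC[C@H]4[C@](C)(CO[Si](C)(C)C(C)(C)C)CCC[C@]4(C)C2=C[C@H]1C3(OC)OC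
A5 | alternative 3 | phenol with seco ring B (2-alkyl-5-methoxyphenol tethered through C7–C6 to C5; silyl enol ether C9(OSi)=C11H2 on C10) | COc1ccc(CC[C@H]2[C@](C)(CO[Si](C)(C)C(C)(C)C)CCC[C@]2(C)C(=C)O[Si](C)(C)C(C)(C)C)c(O)c1
A6 | alternative 3 | bicyclo[3.2.1]oct-3-ene-2,8-dione (C16=O, C13=C14, C15=O, silyloxy on C9) | O=C1C=C[C@]23CC[C@H]4[C@](C)(CO[Si](C)(C)C(C)(C)C)CCC[C@]4(C)[C@@]2(O[Si](C)(C)C(C)(C)C)C[C@H]1C3=O
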